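**Retrosynthetic overview**
1. The gem-diprenyl carbon is cut last (double C-prenylation of des-prenyl trione 22). The acylcyclohexanetrione ring of 22 is opened by a retro-Claisen between the acyl-bearing carbon and the axial carbonyl on the spiro carbon, and triketone 20 is split into acid chloride 19 and the dianion of 6-methylheptane-2,4-dione.
2. Key disconnection: the bond between the ring CH2 next to the spiro carbon and the neighbouring C(OH)CH3 carbon of the cyclohexane, leading back to keto (iodomethyl)malonate 13. Forward, this is a SmI2 Barbier cyclization whose alkoxide lactonizes onto one of the two malonate esters.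
3. Enabling feature: in the cyclohexane ring of the trans-hydrindane, the tertiary hydroxyl and one of the two carbonyl carbons on the spiro carbon are 1,3-cis-diaxial (O–C(CH3)–CH2–C(spiro)–C=O, a γ-hydroxy carbonyl unit). A spiro-malonate can therefore be closed onto a methyl ketone and desymmetrized as a bridging γ-lactone, which records which carbonyl becomes the acyl-enol side of the trione.
4. The cyclopentane with its three stereocentres comes from (+)-limonene oxide: glycol cleavage, aldol condensation, epoxidation, reductive epoxide opening; then malonate alkylation, ozonolysis and iodomethylation.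
5. Ring order: cyclopentane (aldol) → cyclohexane plus temporary lactone (key step) → cyclohexanetrione (Claisen).

Key step: step 10

Remark: the β-triketone of the target is treated as the enol tautomer drawn (its tautomers interconvert), and commercial (+)-limonene oxide is used as its cis/trans mixture because both isomers give the same keto aldehyde.

**Route**

Step 1
Reactants: 1 (+)-limonene oxide (cis/trans mixture of (4R)-1,2-epoxy-p-menth-8-ene)
Product: 3 (3R)-6-oxo-3-(prop-1-en-2-yl)heptanal, via limonene-1,2-diol 2 (not isolated)
Conditions: H5IO6 (1.1 equiv), THF/H2O, 0 °C → rt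
Reagents that add atoms: water, O
Why: Epoxide hydrolysis followed by periodate glycol cleavage (Malaprade reaction) opens the ring between the two oxygenated carbons, and the isopropenyl-bearing stereocentre is not α to either new carbonyl and so cannot epimerize.

Step 2
Reactants: 3 (3R)-6-oxo-3-(prop-1-en-2-yl)heptanal
Product: 4 (S)-2-methyl-5-(prop-1-en-2-yl)cyclopent-1-ene-1-carbaldehyde
Conditions: piperidine (cat.), AcOH (cat.), toluene, reflux (Dean–Stark)
Reagents that add atoms: none
Why: Intramolecular aldol condensation of the aldehyde enamine onto the methyl ketone closes the cyclopentene, the stereocentre being untouched (only its descriptor changes).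

Step 3
Reactants: 4 (S)-2-methyl-5-(prop-1-en-2-yl)cyclopent-1-ene-1-carbaldehyde
Product: 5 epoxy aldehyde (epoxide oxygen trans to the isopropenyl group)
Conditions: H2O2 (30% aq.), NaOH (cat.), MeOH, 0 °C
Reagents that add atoms: hydrogen peroxide, OO
Why: Weitz–Scheffer nucleophilic epoxidation of the enal should occur on the ring face opposite the adjacent isopropenyl group, which places the future tertiary oxygen trans to that group.

Step 4
Reactants: 5 epoxy aldehyde
Product: 7 (1R,2R,3R)-2-(hydroxymethyl)-1-methyl-3-(prop-1-en-2-yl)cyclopentan-1-ol, via β-hydroxy aldehyde 6 (not isolated)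
Conditions: SmI2 (2.2 equiv), THF/MeOH, −90 °C; work-up; DBU (0.1 equiv), CH2Cl2, 0 °C; then NaBH4, MeOH, 0 °C
Reagents that add atoms: none
Why: Reductive cleavage of the α C–O bond of the α,β-epoxy carbonyl compound by samarium diiodide gives the β-hydroxy aldehyde, whose α-centre should equilibrate under base to the isomer with the formyl group trans to the isopropenyl and ring-methyl groups (cis to the hydroxyl) before borohydride reduction fixes it.

Step 5
Reactants: 7 (1R,2R,3R)-2-(hydroxymethyl)-1-methyl-3-(prop-1-en-2-yl)cyclopentan-1-ol
Product: 8 (1R,2S,3R)-2-(iodomethyl)-1-methyl-3-(prop-1-en-2-yl)cyclopentan-1-ol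
Conditions: I2, PPh3, imidazole, CH2Cl2, 0 °C → rt
Reagents that add atoms: iodine, II
Why: Appel-type iodination proceeds by SN2 displacement of the primary oxyphosphonium group only, the tertiary alcohol being too hindered to be activated.

Step 6
Reactants: 8 (1R,2S,3R)-2-(iodomethyl)-1-methyl-3-(prop-1-en-2-yl)cyclopentan-1-ol
Product: 9 triethyl{[(1R,2S,3R)-2-(iodomethyl)-1-methyl-3-(prop-1-en-2-yl)cyclopentyl]oxy}silane
Conditions: TESOTf, 2,6-lutidine, CH2Cl2, −78 → 0 °C
Reagents that add atoms: triethylsilyl trifluoromethanesulfonate, CC[Si](CC)(CC)OS(=O)(=O)C(F)(F)F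
Why: Silylation of the tertiary alcohol with a silyl triflate masks the only protic group, which would otherwise quench the organosamarium of the key step and react during acid chloride formation.

Step 7
Reactants: 9 silyl ether iodide; 10 dibenzyl malonate
Product: 11 dibenzyl 2-{[(1S,2R,5R)-2-methyl-5-(prop-1-en-2-yl)-2-(triethylsilyloxy)cyclopentyl]methyl}malonate
Conditions: 10 (3 equiv), NaH (2.8 equiv), DMF, 60 °C
Reagents that add atoms: none
Why: Malonic ester alkylation (SN2) of the β-branched primary iodide by the soft, weakly basic malonate anion should outrun elimination and leaves all stereocentres untouched.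

Step 8
Reactants: 11 alkylmalonate
Product: 12 dibenzyl 2-{[(1S,2R,5R)-5-acetyl-2-methyl-2-(triethylsilyloxy)cyclopentyl]methyl}malonate
Conditions: O3, CH2Cl2/MeOH, −78 °C; then Me2S, −78 °C → rt
Reagents that add atoms: ozone, [O-][O+]=O
Why: Ozonolysis of the only alkene with reductive work-up unveils the methyl ketone, whose α-centre already has the thermodynamically preferred trans relation to the neighbouring side chain.

Step 9
Reactants: 12 keto malonate
Product: 13 dibenzyl 2-{[(1S,2R,5R)-5-acetyl-2-methyl-2-(triethylsilyloxy)cyclopentyl]methyl}-2-(iodomethyl)malonate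
Conditions: NaH (1.05 equiv), THF/DMF, 0 °C; then CH2I2 (6 equiv), 50 °C
Reagents that add atoms: diiodomethane, ICI
Why: Malonate C-alkylation with diiodomethane is selective because the malonate C–H is far more acidic than the ketone α-hydrogens, and aldol closure of the malonate anion onto the ketone would need a strained trans-fused bicyclo[3.3.0] ring.

Step 10
Reactants: 13 keto (iodomethyl)malonate
Product: 15 bridged γ-lactone benzyl ester, via cyclized alkoxide diester 14 (not isolated)
Conditions: SmI2 (2.5 equiv), NiI2 (1 mol %), THF, −78 → 0 °C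
Reagents that add atoms: none
Why: Two single-electron transfers from samarium diiodide turn the C–I bond into a primary alkylsamarium (trivalent samarium) held by the β-ester carbonyls, which adds to the methyl ketone and forms the CH2–C(OH)CH3 bond of the cyclohexane, after which the tertiary alkoxide attacks the one ester cis to it and expels benzyloxide. The closest known reaction types are the samarium Barbier cyclization of iodoalkyl ketones and the γ-lactone-forming addition of β-metallo esters (homoenolates) to ketones. The cyclohexane closes 6-exo-trig (carbon nucleophile on the ketone carbonyl) and the γ-lactone 5-exo-trig (alkoxide on the ester carbonyl). The new carbinol centre is set by a chair transition state on the trans-disubstituted cyclopentane in which the ketone methyl stays equatorial to avoid a 1,3-diaxial clash with the axial ester, while the ketone oxygen is axial and bridged through samarium to that ester. The spiro carbon, prochiral in 13, becomes stereogenic because only the axial ester can reach the axial alkoxide, so the lactone carbonyl marks the carbonyl that later carries the acyl-enol side of the trione. The step needs ketone addition to outrun protonation, pinacol coupling and attack on the esters, which is secured by the aprotic medium with the tertiary alcohol silylated, the fast nickel-catalysed reduction of the iodide, and the six-membered closure assisted by the quaternary malonate carbon.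

Step 11
Reactants: 15 bridged γ-lactone benzyl ester
Product: 16 lactone carboxylic acid
Conditions: H2 (1 atm), Pd/C, EtOAc, rt
Reagents that add atoms: none
Why: Hydrogenolysis of the benzyl ester on palladium frees the equatorial carboxyl without touching the lactone, the silyl ether or any stereocentre.

Step 12
Reactants: 16 lactone carboxylic acid; 17 6-methylheptane-2,4-dione
Product: 20 lactone triketone, via dilithio diketone 18 (not isolated), via acid chloride 19 (not isolated)
Conditions: 16, 1-chloro-N,N,2-trimethylprop-1-en-1-amine, CH2Cl2, 0 °C → rt; separately 17 (3 equiv), LDA (6 equiv), THF, 0 °C; combine at −78 → −20 °C; aq. NH4Cl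
Reagents that add atoms: none
Why: Harris-type γ-acylation of the β-diketone dianion at its terminal methyl carbon by the acid chloride, which is far more electrophilic than the lactone, makes the equatorial carboxyl the ketone next to the future gem-diprenyl carbon.

Step 13
Reactants: 20 lactone triketone
Product: 22 des-prenyl spiro trione diol, via silyl-protected spirotrione 21 (not isolated)
Conditions: NaOMe (4 equiv), MeOH, 50 °C; then 1 M aq. HCl, THF, rt
Reagents that add atoms: none
Why: Intramolecular Claisen (Dieckmann-type, 6-exo-trig) acylation of the methylene between the central and isovaleryl carbonyls onto the lactone carbonyl closes the trione ring irreversibly as its acidic enolate and releases the tertiary alkoxide, the acid work-up removing the silyl ether while the spiro configuration is carried over from the lactone.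

Step 14
Reactants: 22 des-prenyl spiro trione diol; 23 prenyl bromide
Product: 25 target CNP0198642.2, via monoprenyl trione 24 (not isolated)
Conditions: NaOMe (3.2 equiv), MeOH, 0 °C; 23 (2.3 equiv), 0 °C → rt
Reagents that add atoms: none
Why: Double C-alkylation (SN2) of the only remaining ring methylene, flanked by two carbonyls, is the classical geminal prenylation of acylphloroglucinol-derived triketone enolates and affects neither tertiary alcohol nor any stereocentre.

**Compound list**
1 | (+)-limonene oxide, (4R)-1,2-epoxy-p-menth-8-ene, cis/trans mixture | CC12OC1C[C@@H](CC2)C(C)=C | starting material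
2 | (4R)-p-menth-8-ene-1,2-diol (limonene-1,2-diol) | CC1(O)C(O)C[C@@H](CC1)C(C)=C | intermediate
3 | (3R)-6-oxo-3-(prop-1-en-2-yl)heptanal | O=CC[C@@H](CCC(C)=O)C(C)=C | intermediate
4 | (S)-2-methyl-5-(prop-1-en-2-yl)cyclopent-1-ene-1-carbaldehyde | O=CC1=C(C)CC[C@H]1C(C)=C | intermediate
5 | 5-methyl-2-(prop-1-en-2-yl)-6-oxabicyclo[3.1.0]hexane-1-carbaldehyde, epoxide oxygen trans to the isopropenyl group | O=C[C@@]12O[C@]1(C)CC[C@H]2C(C)=C | intermediate
6 | (1S,2R,5R)-2-hydroxy-2-methyl-5-(prop-1-en-2-yl)cyclopentane-1-carbaldehyde | O=C[C@H]1[C@@H](CC[C@@]1(C)O)C(C)=C | intermediate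
7 | (1R,2R,3R)-2-(hydroxymethyl)-1-methyl-3-(prop-1-en-2-yl)cyclopentan-1-ol | OC[C@H]1[C@@H](CC[C@@]1(C)O)C(C)=C | intermediate
8 | (1R,2S,3R)-2-(iodomethyl)-1-methyl-3-(prop-1-en-2-yl)cyclopentan-1-ol | IC[C@H]1[C@@H](CC[C@@]1(C)O)C(C)=C | intermediate
9 | triethyl{[(1R,2S,3R)-2-(iodomethyl)-1-methyl-3-(prop-1-en-2-yl)cyclopentyl]oxy}silane | IC[C@H]1[C@@H](CC[C@@]1(C)O[Si](CC)(CC)CC)C(C)=C | intermediate
10 | dibenzyl malonate | O=C(OCc1ccccc1)CC(=O)OCc1ccccc1 | starting material
11 | dibenzyl 2-{[(1S,2R,5R)-2-methyl-5-(prop-1-en-2-yl)-2-(triethylsilyloxy)cyclopentyl]methyl}malonate | O=C(OCc1ccccc1)C(C(=O)OCc1ccccc1)C[C@H]1[C@@H](CC[C@@]1(C)O[Si](CC)(CC)CC)C(C)=C | intermediate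
12 | dibenzyl 2-{[(1S,2R,5R)-5-acetyl-2-methyl-2-(triethylsilyloxy)cyclopentyl]methyl}malonate | O=C(OCc1ccccc1)C(C(=O)OCc1ccccc1)C[C@H]1[C@@H](CC[C@@]1(C)O[Si](CC)(CC)CC)C(C)=O | intermediate
13 | dibenzyl 2-{[(1S,2R,5R)-5-acetyl-2-methyl-2-(triethylsilyloxy)cyclopentyl]methyl}-2-(iodomethyl)malonate | ICC(C(=O)OCc1ccccc1)(C(=O)OCc1ccccc1)C[C@H]1[C@@H](CC[C@@]1(C)O[Si](CC)(CC)CC)C(C)=O | intermediate
14 | dibenzyl trans-octahydroindene-6,6-dicarboxylate with 4-hydroxy-4-methyl (hydroxyl axial) and 1-methyl-1-(triethylsilyloxy) groups; formed as its trivalent-samarium alkoxide, drawn as the free alcohol | O=C(OCc1ccccc1)C2(C(=O)OCc1ccccc1)C[C@H]3[C@@H](CC[C@@]3(C)O[Si](CC)(CC)CC)[C@@](C)(O)C2 | intermediate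
15 | bridged γ-lactone benzyl ester: the axial 4-oxygen of 14 lactonized onto the axial 6-carboxyl, equatorial benzyl ester retained | O=C(OCc1ccccc1)[C@@]2(C[C@H]3[C@@H](CC[C@@]3(C)O[Si](CC)(CC)CC)[C@@](C)(O4)C2)C4=O | intermediate
16 | lactone carboxylic acid (equatorial CO2H on the spiro-carbon precursor) | OC(=O)[C@@]2(C[C@H]3[C@@H](CC[C@@]3(C)O[Si](CC)(CC)CC)[C@@](C)(O4)C2)C4=O | intermediate
17 | 6-methylheptane-2,4-dione | CC(=O)CC(=O)CC(C)C | starting material
18 | dilithium 1,3-dianion of 6-methylheptane-2,4-dione | [Li+].[Li+].[CH2-]C(=O)[CH-]C(=O)CC(C)C | intermediate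
19 | lactone acid chloride | ClC(=O)[C@@]2(C[C@H]3[C@@H](CC[C@@]3(C)O[Si](CC)(CC)CC)[C@@](C)(O4)C2)C4=O | intermediate
20 | lactone triketone: 7-methyloctane-1,3,5-trione attached through C-1 to the lactone-bearing quaternary carbon | CC(C)CC(=O)CC(=O)CC(=O)[C@@]2(C[C@H]3[C@@H](CC[C@@]3(C)O[Si](CC)(CC)CC)[C@@](C)(O4)C2)C4=O | intermediate
21 | silyl-protected spiro acylcyclohexanetrione (ring CH2 unsubstituted, tertiary cyclohexanol free) | C1C(=O)[C@@]2(C[C@H]3[C@@H](CC[C@@]3(C)O[Si](CC)(CC)CC)[C@@](C)(O)C2)C(=O)C(C(=O)CC(C)C)=C1O | intermediate
22 | des-prenyl spiro trione diol (target lacking both prenyl groups) | C1C(=O)[C@@]2(C[C@H]3[C@@H](CC[C@@]3(C)O)[C@@](C)(O)C2)C(=O)C(C(=O)CC(C)C)=C1O | intermediate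
23 | prenyl bromide (1-bromo-3-methylbut-2-ene) | CC(C)=CCBr | starting material
24 | monoprenyl trione (one prenyl group on the ring carbon between the carbonyls) | CC(C)=CCC1C(=O)[C@@]2(C[C@H]3[C@@H](CC[C@@]3(C)O)[C@@](C)(O)C2)C(=O)C(C(=O)CC(C)C)=C1O | intermediate
25 | CNP0198642.2: 5-hydroxy-4-(3-methylbutanoyl)-6,6-bis(3-methylbut-2-en-1-yl)cyclohex-4-ene-1,3-dione spiro-fused at C-2 to C-5′ of a trans-octahydroindene bearing 3′-hydroxy-3′-methyl and 7′-hydroxy-7′-methyl groups (spiro carbon S, C-3′ R, C-3a′ S, C-7′ S, C-7a′ R) | CC(C)=CCC1(CC=C(C)C)C(=O)[C@@]2(C[C@H]3[C@@H](CC[C@@]3(C)O)[C@@](C)(O)C2)C(=O)C(C(=O)CC(C)C)=C1O | target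

**Summary**
Total steps: 14. Longest linear sequence: 14 steps (1 → 25); compounds 10, 17 and 23 are commercial reagents.

Steps most likely to fail:

Risk 1, step 4. The base equilibration of the β-hydroxy aldehyde may instead cause β-elimination of the tertiary hydroxyl or retro-aldol ring opening, or the epimerization at the formyl-bearing carbon may stay incomplete. The fallback sets out from 5 and moves the epimerizable centre to the ester oxidation level. Pinnick oxidation (NaClO2, NaH2PO4, 2-methylbut-2-ene) gives the epoxy acid F1, and methylation (MeI, K2CO3, DMF) gives the epoxy methyl ester F2. Reductive epoxide opening (SmI2, HMPA, N,N-dimethylethanolamine, THF) followed by NaOMe/MeOH equilibration gives the β-hydroxy ester F3, which tolerates base far better and settles in the trans arrangement. LiAlH4 reduction returns to the route at diol 7.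

Risk 2, step 12. O-acylation or double acylation of the dianion, competing attack on the lactone, and cyclodehydration of the triketone to a pyranone during work-up may erode the acylation. The fallback sets out from 16 (through acid chloride 19 as before) and replaces the strongly basic dianion by a neutral nucleophile: 17 is converted (TMSCl/Et3N, then LDA/TMSCl) into the bis(trimethylsilyl) dienol ether F4. Mukaiyama-type γ-acylation of F4 with 19 (cat. TMSOTf, CH2Cl2, −78 → 20 °C) and mild aqueous work-up rejoins the route at triketone 20.

Risk 3, step 14. O-prenylation, arrest after the first alkylation, and alkylation at the acyl-bearing carbon may compete with geminal C-prenylation. The fallback sets out from 22: Tsuji–Trost double C-allylation with allyl methyl carbonate and Pd(PPh3)4 (zerovalent palladium; O-allyl products re-ionize and funnel to carbon) gives the gem-diallyl trione F5. Double cross-metathesis with 2-methylbut-2-ene using the second-generation Grubbs catalyst RuCl2(=CHPh)(PCy3)(H2IMes) converts both allyl groups into prenyl groups and arrives at target 25.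

Further compounds
F1 | step 4 | epoxy acid: 5-methyl-2-(prop-1-en-2-yl)-6-oxabicyclo[3.1.0]hexane-1-carboxylic acid, epoxide oxygen trans to the isopropenyl group | OC(=O)[C@@]12O[C@]1(C)CC[C@H]2C(C)=C
F2 | step 4 | epoxy methyl ester: methyl 5-methyl-2-(prop-1-en-2-yl)-6-oxabicyclo[3.1.0]hexane-1-carboxylate | COC(=O)[C@@]12O[C@]1(C)CC[C@H]2C(C)=C
F3 | step 4 | β-hydroxy ester: methyl (1S,2R,5R)-2-hydroxy-2-methyl-5-(prop-1-en-2-yl)cyclopentane-1-carboxylate | COC(=O)[C@H]1[C@@H](CC[C@@]1(C)O)C(C)=C
F4 | step 12 | 6-methyl-2,4-bis(trimethylsilyloxy)hepta-1,3-diene | C=C(O[Si](C)(C)C)C=C(O[Si](C)(C)C)CC(C)C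
F5 | step 14 | gem-diallyl trione (target with allyl in place of both prenyl groups) | C=CCC1(CC=C)C(=O)[C@@]2(C[C@H]3[C@@H](CC[C@@]3(C)O)[C@@](C)(O)C2)C(=O)C(C(=O)CC(C)C)=C1O
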